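## Structural features

The target is a spiro homoisoflavanone: a 5,7-dimethoxychroman-4-one (aromatic ring A fused to the pyranone O1–C2–C3–C4) whose C3 is at the same time C1' of a 1,2-dihydrobenzocyclobutene (methylene C2', ring B carbons C2a', C3'–C6', C6a'). This spiro carbon is the only stereocentre. It is an all-carbon quaternary centre of (S) configuration bonded to the ketone carbon C4, the oxygen-bearing methylene C2, the cyclobutene methylene C2' and the ring B fusion carbon C6a'; it has no stereogenic neighbour and no α-hydrogen, so it cannot epimerise by enolisation. Ring B carries methoxy groups at C5' and C6', the latter directly beside the fusion carbon that holds the spiro centre, and ring A carries methoxy groups at C5 and C7, so the ketone is flanked by ortho-substituted arenes on both sides. The fragile element is the benzocyclobutene: it is strained and can open thermally to an ortho-quinodimethane in which the spiro carbon is planar, a process that an acyl group on that carbon makes easier and that would erase the configuration; the C5 methoxy group peri to the carbonyl is the first to be lost to strong Lewis acids. The real difficulty is to join a congested, configurationally defined quaternary carbon of a strained ring to the acyl carbon of a phloroglucinol-type arene without electrophilic acylation, which would be regiochemically ambiguous on ring A and would push a tertiary acylium ion towards loss of CO. The key step exploits the fact that the acyl carbon C4 sits on C4a and the ether oxygen O1 on the neighbouring C8a, with the C5 methoxy group beside C4a: this is the pattern left when the O–C(acyl) bond of a carboxylate is added across the triple bond of 3,5-dimethoxybenzyne.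

## Logic of the disconnections

**22 to 21.** Cutting the O1–C2 bond of 22 opens the pyranone and gives 21. The forward reaction is a 6-exo-tet attack of a phenoxide on a primary chloride, and the cut uncovers an ortho-hydroxyaryl ketone, the direct product type of the key step. One ring is removed and nothing else changes. The forward step demands an SN2 reaction at a carbon attached to the quaternary centre, run below the temperature at which the four-membered ring could open. No iodide is added, because halide exchange at so hindered a carbon would gain nothing.

**21 to 10 and 18.** In 21 the C4–C4a and O1–C8a bonds are cut in one operation. This leads to acid 10, used as its caesium salt 19, and to aryne 20, released from 18. The cut separates the molecule into its two aromatic halves, each with its full methoxy pattern, and replaces an electrophilic acylation by a nucleophilic addition whose regiochemistry is fixed by the methoxy group beside the triple bond of 20. The forward step demands that the acyl shift to carbon outruns protonation of the aryl anion (dried 19, no protic or nitrile solvent). The chloromethyl group of 19 must stay a spectator, and the temperature must stay far below that needed for ring opening. The chloride is kept because any early closure of the product phenoxide gives 22 itself.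

**18 to 11.** 18 is traced through 16 and 12 to 11 by cutting the O–S bond of the triflate, the aryl–Si bond and the carbamoyl C–O bond. The carbamate is chosen because it directs lithiation to the carbon between itself and a methoxy group and is later exchanged for triflate in one flask through 17. The gain is a commercial phenol in three steps. The demand is lithiation of 13 at the carbamate-flanked position (giving 14) and not between the two methoxy groups.

**10 to 8.** 10 is traced to its tert-butyl ester 9, and 9 to racemic 8; no skeletal bond is cut. The tert-butyl ester lets 10 be released by acid, so that a β-chloro carboxylate is never generated in hot aqueous base. The antipode is selected at 8 because this is the first compound after the only high-temperature step, and every later step stays at or below 60 °C. The demand is a clean separation of antipodes and a secure assignment of configuration.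

**8 to 7.** The aryl–CH2 bond of the four-membered ring (C2–C2a) of 8 is cut, giving 7. The cut is made there because a methyl group on a quaternary benzylic carbon ortho to a bromide is the established substrate for palladium-catalysed four-ring formation. The gain is an open-chain ester. The demand is C–H cleavage at the methyl group and not at the CH2Cl methylene, and an alkyl chloride that ignores zerovalent palladium.

**7 to 3.** The bonds from the α-carbon of 7 to CH2Cl and to CH3 are cut in turn, leading through 5 to 3 (enolates 6 and 4). The chloromethyl group is introduced directly as an electrophile, so no protecting group, no hydrogenolysis and no chlorination of a neopentyl-type alcohol are needed. Methylation comes first, so that the chloride is attached only when no α-hydrogen remains for elimination. The demand is C-alkylation of a hindered, fully substituted enolate.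

**3 to 1.** 3 is traced to 2 and then to 1 by cutting the ester O–C(tert-butyl) bond and the aryl–Br bond. The bromide is placed para to the C3 methoxy group, the site favoured by electrophilic substitution. The demand is regioselective bromination at that one position.

## Other disconnections considered

**Alternative 1:** The cut passes through three ring B bonds: C3'–C4' and C5'–C6' to the two carbons of a monoalkyne, and C2a'–C6a' between the inner carbons of a 1,5-diyne. In the forward direction CpCo(CO)2 would cocyclise the diyne A2 (a 3-propargyl-3-silylethynyl chromanone) with methoxy(trimethylsilyl)acetylene A3 to give A1, closing ring B and the cyclobutene at once.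

- In its favour: three carbon–carbon bonds and two rings in one step on a finished chromanone, and no palladium C–H activation. In bonds and rings formed per step this alternative is the better of the two, since the chosen key step forms two bonds and no ring.
- Against it: A1 carries one methoxy group and two silyl groups on ring B. The silyl group at C6' would have to be turned into a methoxy group and the one at C4' into hydrogen. Both are ortho to the same methoxy group, so telling them apart is uncertain and costs several steps. The orientation of A3 in the cocyclisation rests only on steric repulsion between silyl groups, and an ynol ether is prone to self-trimerisation.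
- Stereochemistry: the quaternary centre of A2, with an alkynyl and a propargyl group α to a ketone, has no obvious enantioselective entry, so a separation of antipodes would still be needed; on this point the two plans are equal.
- Heat: the cocyclisation usually needs heat or light, and A1 is already an acyl benzocyclobutene, the thermally most sensitive form of the ring system. The chosen plan brings all four methoxy groups in from commercial arenes and makes the four-membered ring at the ester stage.

**Alternative 2:** The cut is the same aryl–CH2 bond of the cyclobutene as in the chosen route, but made on the gem-dimethyl ester A5, so that the C–H cleavage selects one of two enantiotopic methyl groups. Zerovalent palladium from Pd2(dba)3 with a chiral ligand and K2CO3 would give A4 with the quaternary stereocentre set. After saponification, a palladium-catalysed β-C–H lactonisation of the remaining methyl group would give the spiro β-lactone A6, and opening of A6 by chloride at the methylene would join the chosen route at 10.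

- In its favour: asymmetric catalysis in place of a separation of antipodes, so no half of the material is discarded, and A5 is made by a single double methylation. On throughput and on the simplicity of the alkylation this alternative is the better one. The step count to 10 is about equal.
- Against it: enantioselective methyl C–H arylation is established mainly for five-membered rings. Here it would have to work for a four-membered ring near 140 °C, where reversible ring opening of A4 could erode the enantiomeric purity. The later lactonisation must choose the methyl group over the benzylic ring methylene and build a β-lactone spiro-fused to a cyclobutene, and the chloride must then open A6 at the hindered CH2–O carbon and not at the acyl carbon.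
- Comparison: the chosen plan uses the same hot C–H arylation but asks no stereochemical or site-selective question of it beyond methyl against CH2Cl.

**Alternative 3:** The cut is the C3–C4 bond of the chromanone. A chiral triazolium-derived N-heterocyclic carbene would add the aldehyde C–H of A8 across its 1,1-disubstituted alkene to give A7, setting the quaternary C3 with a methyl group. A final methyl C–H arylation of A7 would close the cyclobutene and give 22.

- In its favour: the reaction type is documented for chromanones with a methyl-bearing quaternary C3, the stereocentre is set by catalysis, and the sequence would be several steps shorter. In enantiocontrol by design and in step economy this alternative is the better one.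
- Against it: the aldehyde of A8 lies on a 2,4,6-trioxygenated ring and is a poor acceptor for the carbene, and the alkene carries an aryl group with bromine and methoxy on both ortho positions, twisted and hindered. More seriously, the last step would create an acyl benzocyclobutene at about 140 °C from an enantioenriched ketone. Ring opening of that product would make C3 planar, so the configuration set earlier would be at risk exactly when it can no longer be corrected, and the C2 methylene offers a competing C–H site.
- Comparison: the chosen plan runs the hot step on a racemic ester before the antipode is selected and before the ketone exists, at the price of more steps and a discarded antipode.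

Key step: step 11

Assumption (remark on the chemistry): the elution order of the antipodes in step 6 is not predicted; the (R) antipode is to be identified by anomalous-dispersion X-ray analysis (chlorine) of the acid obtained from each fraction before material is carried on. Benzocyclobutene compounds are numbered C1 (quaternary), C2 (CH2), C2a, C3–C6, C6a.

## Route

**Step 1**
Reactants: 1 (2,3-dimethoxyphenyl)acetic acid
Product: 2 2-(6-bromo-2,3-dimethoxyphenyl)acetic acid
Conditions: NBS (1.05 equiv), MeCN, 0 °C to rt, dark
Reagents that add atoms: N-bromosuccinimide, O=C1CCC(=O)N1Br
Why: Electrophilic aromatic bromination; the C3 methoxy group is the only one that can lie in the ring plane (the C2 methoxy group is twisted by its two neighbours), and its para position C6 is also ortho to the alkyl chain, so bromine should enter there.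

**Step 2**
Reactants: 2 2-(6-bromo-2,3-dimethoxyphenyl)acetic acid
Product: 3 tert-butyl 2-(6-bromo-2,3-dimethoxyphenyl)acetate
Conditions: t-BuOC(=NH)CCl3 (2 equiv), CH2Cl2–cyclohexane, rt
Reagents that add atoms: tert-butyl 2,2,2-trichloroacetimidate, CC(C)(C)OC(=N)C(Cl)(Cl)Cl
Why: Acid-promoted O-alkylation of the carboxylic acid by the protonated imidate (tert-butyl esterification); the tert-butyl ester tolerates enolate chemistry and hot carbonate and can later be removed without hydroxide.

**Step 3**
Reactants: 3 tert-butyl 2-(6-bromo-2,3-dimethoxyphenyl)acetate
Product: 5 tert-butyl 2-(6-bromo-2,3-dimethoxyphenyl)propanoate (racemic), via lithium enolate 4 (not isolated)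
Conditions: LiN(i-Pr)2 (1.05 equiv), THF, −78 °C; MeI (1.1 equiv), −78 to 0 °C
Reagents that add atoms: iodomethane, CI
Why: Ester enolate C-alkylation; one equivalent of amide base at low temperature should give monomethylation, and the benzylic α-proton is removed far faster than the base can attack the aryl bromide.

**Step 4**
Reactants: 5 tert-butyl 2-(6-bromo-2,3-dimethoxyphenyl)propanoate (racemic)
Product: 7 tert-butyl 2-(6-bromo-2,3-dimethoxyphenyl)-3-chloro-2-methylpropanoate (racemic), via lithium enolate 6 (not isolated)
Conditions: LiN(i-Pr)2 (1.1 equiv), THF, −78 °C; ClCH2I (1.5 equiv), DMPU, −78 °C to rt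
Reagents that add atoms: chloroiodomethane, ClCI
Why: SN2 C-alkylation of the fully substituted enolate at the iodine-bearing carbon of the dihalomethane, iodide being by far the better leaving group; the product is a neopentyl-type chloride without α-hydrogen, so it can neither alkylate a second enolate nor eliminate. The quaternary centre forms as a racemate and its antipode is selected in step 6.

**Step 5**
Reactants: 7 tert-butyl 2-(6-bromo-2,3-dimethoxyphenyl)-3-chloro-2-methylpropanoate (racemic)
Product: 8 tert-butyl 1-(chloromethyl)-5,6-dimethoxy-1,2-dihydrobenzocyclobutene-1-carboxylate (racemic)
Conditions: Pd(OAc)2 (10 mol%), P(t-Bu)3·HBF4 (20 mol%), K2CO3 (1.5 equiv), DMF, 140 °C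
Reagents that add atoms: none
Why: Palladium-catalysed intramolecular C(sp3)–H arylation: zerovalent palladium inserts into the C–Br bond, carbonate-assisted concerted metalation–deprotonation of the methyl group gives a five-membered palladacycle of divalent palladium, and reductive elimination closes the four-membered ring. The quaternary benzylic carbon excludes β-hydride elimination; methyl C–H bonds are cleaved in preference to the CH2Cl methylene, and a neopentyl-type chloride should resist SN2-type oxidative addition.

**Step 6**
Reactants: 8 tert-butyl 1-(chloromethyl)-5,6-dimethoxy-1,2-dihydrobenzocyclobutene-1-carboxylate (racemic)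
Product: 9 tert-butyl (R)-1-(chloromethyl)-5,6-dimethoxy-1,2-dihydrobenzocyclobutene-1-carboxylate
Conditions: preparative SFC on amylose tris(3,5-dimethylphenylcarbamate), CO2–i-PrOH, 35 °C
Reagents that add atoms: none
Why: Resolution by chromatography on a chiral stationary phase, on which the antipodes of a neutral aryl ester form diastereomeric adsorbates of different stability; it is placed after the only 140 °C step, and all later steps stay at or below 60 °C, so reversible opening of the four-membered ring should not scramble the selected centre.

**Step 7**
Reactants: 9 tert-butyl (R)-1-(chloromethyl)-5,6-dimethoxy-1,2-dihydrobenzocyclobutene-1-carboxylate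
Product: 10 (R)-1-(chloromethyl)-5,6-dimethoxy-1,2-dihydrobenzocyclobutene-1-carboxylic acid
Conditions: CF3CO2H, Et3SiH (2 equiv), CH2Cl2, 0 °C to rt
Reagents that add atoms: none
Why: Acidolysis of the tert-butyl ester; the tert-butyl cation is reduced by the silane so that it cannot alkylate the electron-rich ring B, and no base is present that could turn the β-chloro acid into a reactive carboxylate. The quaternary centre is not touched.

**Step 8**
Reactants: 11 3,5-dimethoxyphenol
Product: 12 3,5-dimethoxyphenyl N-isopropylcarbamate
Conditions: i-PrNCO (1.2 equiv), Et3N (0.2 equiv), CH2Cl2, rt
Reagents that add atoms: isopropyl isocyanate, CC(C)N=C=O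
Why: Base-catalysed addition of the phenol to the isocyanate (carbamoylation), installing a directing group that can later be removed under mild base.

**Step 9**
Reactants: 12 3,5-dimethoxyphenyl N-isopropylcarbamate
Product: 16 3,5-dimethoxy-2-(trimethylsilyl)phenyl N-isopropylcarbamate, via N-silyl carbamate 13 (not isolated), via aryllithium 14 (not isolated), via N-silyl C-silyl carbamate 15 (not isolated)
Conditions: TBSOTf (1.1 equiv), TMEDA, Et2O, 0 °C to rt; n-BuLi, TMEDA, −78 °C; Me3SiCl, −78 °C to rt; aq NaHSO4
Reagents that add atoms: chlorotrimethylsilane, C[Si](C)(C)Cl
Why: Directed ortho-metalation: silylation of the N–H masks the acidic proton, the carbamate then directs lithiation to the carbon between itself and a methoxy group (two cooperating directing groups, stronger than the pair of methoxy groups at C4), and the aryllithium is silylated; the N-silyl group is hydrolysed on acidic work-up.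

**Step 10**
Reactants: 16 3,5-dimethoxy-2-(trimethylsilyl)phenyl N-isopropylcarbamate
Product: 18 3,5-dimethoxy-2-(trimethylsilyl)phenyl trifluoromethanesulfonate, via 3,5-dimethoxy-2-(trimethylsilyl)phenol 17 (not isolated)
Conditions: DBU, Et2NH, MeCN, 40 °C; then PhNTf2, rt
Reagents that add atoms: N-phenylbis(trifluoromethanesulfonimide), O=S(=O)(N(c1ccccc1)S(=O)(=O)C(F)(F)F)C(F)(F)F
Why: E1cB cleavage of the secondary carbamate (deprotonation at nitrogen, loss of phenoxide, trapping of isopropyl isocyanate by diethylamine) followed by O-triflation of the phenoxide in the same flask, which avoids isolating the protodesilylation-prone silyl phenol.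

**Step 11**
Reactants: 10 (R)-1-(chloromethyl)-5,6-dimethoxy-1,2-dihydrobenzocyclobutene-1-carboxylic acid; 18 3,5-dimethoxy-2-(trimethylsilyl)phenyl trifluoromethanesulfonate
Product: 21 (R)-[1-(chloromethyl)-5,6-dimethoxy-1,2-dihydrobenzocyclobuten-1-yl](2-hydroxy-4,6-dimethoxyphenyl)methanone, via caesium carboxylate 19 (not isolated), via 3,5-dimethoxybenzyne 20 (not isolated)
Conditions: Cs2CO3 (0.5 equiv), MeOH, rt, evaporate and dry; then 18 (1.3 equiv), CsF (3 equiv), 18-crown-6 (3 equiv), THF, 40 °C; 1 M HCl work-up
Reagents that add atoms: none
Why: Fluoride removes the silyl group of 18 and triflate leaves, giving aryne 20, whose triple bond is distorted by the inductively withdrawing methoxy group beside it so that nucleophiles add at the carbon remote from that group, the future C8a. The carboxylate oxygen of 19 adds there and the aryl anion appears at the future C4a, next to the methoxy group that stabilises it. This anion attacks the carbonyl of the aryl ester just formed through a four-membered alkoxide, which collapses to the caesium phenoxide of the ketone, a 1,3 oxygen-to-carbon acyl shift of the anionic Fries type; acid work-up gives 21. The closest known reaction type is the fluoride-induced carbon–oxygen addition of carboxylic acids to arynes that gives ortho-hydroxyaryl ketones. No ring is closed and no stereocentre is formed; the quaternary centre of 10 takes no part and has no α-hydrogen, so its configuration should be carried over unchanged. The step needs regioselectivity (secured by the methoxy group beside the aryne bond) and acyl transfer ahead of protonation (secured by the dried, preformed caesium salt in THF, with no free acid and no nitrile solvent as proton donors). It also needs an untouched chloromethyl group: the only intramolecular competitor is a 4-exo attack of the carboxylate on a neopentyl-type carbon, which would give a β-lactone spiro-fused to a cyclobutene and should be slow at 40 °C. The mild temperature also keeps the benzocyclobutene closed, the small excess of 18 limits a second arylation of the product phenoxide, and any phenoxide that already closes onto the chloromethyl group gives 22 and is not lost.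

**Step 12**
Reactants: 21 (R)-[1-(chloromethyl)-5,6-dimethoxy-1,2-dihydrobenzocyclobuten-1-yl](2-hydroxy-4,6-dimethoxyphenyl)methanone
Product: 22 (S)-4,5,5',7'-tetramethoxyspiro[bicyclo[4.2.0]octa-1,3,5-triene-7,3'-chroman]-4'-one (the target; chromanone C3 is C1 of the 5,6-dimethoxy-1,2-dihydrobenzocyclobutene)
Conditions: K2CO3 (2 equiv), DMF, 60 °C
Reagents that add atoms: none
Why: Intramolecular Williamson etherification: the phenoxide, made more acidic by the ortho acyl group, attacks the chloromethyl carbon in a 6-exo-tet SN2 reaction that forms O1–C2; the two other substituents of the neighbouring quaternary carbon are tied back in the four-membered ring, which opens the backside trajectory. No α-hydrogen is present, so neither elimination nor epimerisation can occur; the descriptor changes from (R) to (S) only because the CIP priorities change.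

## Compound list

1 | (2,3-dimethoxyphenyl)acetic acid | COc1cccc(CC(=O)O)c1OC | starting material
2 | 2-(6-bromo-2,3-dimethoxyphenyl)acetic acid | COc1ccc(Br)c(CC(=O)O)c1OC | intermediate
3 | tert-butyl 2-(6-bromo-2,3-dimethoxyphenyl)acetate | COc1ccc(Br)c(CC(=O)OC(C)(C)C)c1OC | intermediate
4 | lithium enolate of 3 (not isolated) | [Li+].[O-]C(OC(C)(C)C)=Cc1c(Br)ccc(OC)c1OC | intermediate
5 | tert-butyl 2-(6-bromo-2,3-dimethoxyphenyl)propanoate, racemic | COc1ccc(Br)c(C(C)C(=O)OC(C)(C)C)c1OC | intermediate
6 | lithium enolate of 5 (not isolated) | [Li+].[O-]C(OC(C)(C)C)=C(C)c1c(Br)ccc(OC)c1OC | intermediate
7 | tert-butyl 2-(6-bromo-2,3-dimethoxyphenyl)-3-chloro-2-methylpropanoate, racemic | COc1ccc(Br)c(C(C)(CCl)C(=O)OC(C)(C)C)c1OC | intermediate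
8 | tert-butyl 1-(chloromethyl)-5,6-dimethoxy-1,2-dihydrobenzocyclobutene-1-carboxylate, racemic | CC(C)(C)OC(=O)C1(CCl)Cc2ccc(OC)c(OC)c21 | intermediate
9 | tert-butyl (R)-1-(chloromethyl)-5,6-dimethoxy-1,2-dihydrobenzocyclobutene-1-carboxylate | CC(C)(C)OC(=O)[C@@]1(CCl)Cc2ccc(OC)c(OC)c21 | intermediate
10 | (R)-1-(chloromethyl)-5,6-dimethoxy-1,2-dihydrobenzocyclobutene-1-carboxylic acid | OC(=O)[C@@]1(CCl)Cc2ccc(OC)c(OC)c21 | intermediate
11 | 3,5-dimethoxyphenol | COc1cc(O)cc(OC)c1 | starting material
12 | 3,5-dimethoxyphenyl N-isopropylcarbamate | COc1cc(OC)cc(OC(=O)NC(C)C)c1 | intermediate
13 | 3,5-dimethoxyphenyl N-(tert-butyldimethylsilyl)-N-isopropylcarbamate (not isolated) | COc1cc(OC)cc(OC(=O)N(C(C)C)[Si](C)(C)C(C)(C)C)c1 | intermediate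
14 | 2-lithio derivative of 13 (not isolated) | [Li]c1c(OC)cc(OC)cc1OC(=O)N(C(C)C)[Si](C)(C)C(C)(C)C | intermediate
15 | 3,5-dimethoxy-2-(trimethylsilyl)phenyl N-(tert-butyldimethylsilyl)-N-isopropylcarbamate (not isolated) | COc1cc(OC)c([Si](C)(C)C)c(OC(=O)N(C(C)C)[Si](C)(C)C(C)(C)C)c1 | intermediate
16 | 3,5-dimethoxy-2-(trimethylsilyl)phenyl N-isopropylcarbamate | COc1cc(OC)c([Si](C)(C)C)c(OC(=O)NC(C)C)c1 | intermediate
17 | 3,5-dimethoxy-2-(trimethylsilyl)phenol (not isolated) | COc1cc(OC)c([Si](C)(C)C)c(O)c1 | intermediate
18 | 3,5-dimethoxy-2-(trimethylsilyl)phenyl trifluoromethanesulfonate | COc1cc(OC)c([Si](C)(C)C)c(OS(=O)(=O)C(F)(F)F)c1 | intermediate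
19 | caesium (R)-1-(chloromethyl)-5,6-dimethoxy-1,2-dihydrobenzocyclobutene-1-carboxylate (not isolated) | [Cs+].[O-]C(=O)[C@@]1(CCl)Cc2ccc(OC)c(OC)c21 | intermediate
20 | 3,5-dimethoxybenzyne (not isolated) | COC1=CC(OC)=CC#C1 | intermediate
21 | (R)-[1-(chloromethyl)-5,6-dimethoxy-1,2-dihydrobenzocyclobuten-1-yl](2-hydroxy-4,6-dimethoxyphenyl)methanone | COc1cc(O)c(C(=O)[C@@]2(CCl)Cc3ccc(OC)c(OC)c32)c(OC)c1 | intermediate
22 | (S)-4,5,5',7'-tetramethoxyspiro[bicyclo[4.2.0]octa-1,3,5-triene-7,3'-chroman]-4'-one | COc1cc(OC)c2c(c1)OC[C@@]1(Cc3ccc(OC)c(OC)c31)C2=O | target

## Step count and least certain steps

Total step count: 12 (steps 1–7 for the acid, steps 8–10 for the aryne precursor, steps 11 and 12 for the union and ring closure). Longest linear sequence: 9 steps (steps 1–7, 11, 12).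

**Step 11 (key step).** Three processes are most likely to interfere. The caesium carboxylate may alkylate itself at the chloromethyl carbon (β-lactone formation) before the aryne is trapped, because a dry caesium carboxylate in an ether solvent is a strong nucleophile. The aryl anion may be protonated before the acyl shift if traces of water or acid remain, which stops the reaction at the aryl ester. The product phenoxide may be arylated a second time. Fallback, forming the same two bonds stepwise without a free carboxylate or an aryne: 10 is converted with oxalyl chloride and catalytic DMF in CH2Cl2 into (S)-1-(chloromethyl)-5,6-dimethoxy-1,2-dihydrobenzocyclobutene-1-carbonyl chloride F1. 11 is brominated ortho to the hydroxy group with N-bromosuccinimide in CH2Cl2 at −78 °C to give 2-bromo-3,5-dimethoxyphenol F2. F1 and F2 are joined with Et3N and catalytic DMAP to the aryl ester, 2-bromo-3,5-dimethoxyphenyl (R)-1-(chloromethyl)-5,6-dimethoxy-1,2-dihydrobenzocyclobutene-1-carboxylate F3. Treatment of F3 with n-BuLi in THF at −100 °C should trigger bromine–lithium exchange and an anionic Fries rearrangement of the acyl group to carbon; protonation on work-up returns to the route at 21.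

**Step 5.** The concern is loss of site or chemoselectivity at palladium: C–H cleavage at the CH2Cl methylene, reduction of the C–Br bond without cyclisation, or slow consumption of the alkyl chloride by zerovalent palladium at 140 °C. Fallback, in which no carbon–chlorine bond is present during the palladium step: enolate 6, generated from 5 as in step 4, is alkylated with benzyl chloromethyl ether to give tert-butyl 3-(benzyloxy)-2-(6-bromo-2,3-dimethoxyphenyl)-2-methylpropanoate F4. The same C–H arylation conditions should give tert-butyl 1-[(benzyloxy)methyl]-5,6-dimethoxy-1,2-dihydrobenzocyclobutene-1-carboxylate F5. Hydrogenolysis (H2, Pd on carbon, EtOAc) gives tert-butyl 1-(hydroxymethyl)-5,6-dimethoxy-1,2-dihydrobenzocyclobutene-1-carboxylate F6, and an Appel reaction (PPh3, CCl4, MeCN, 60 °C) returns to the route at 8.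

**Step 4.** The concern is sluggish C-alkylation of the hindered enolate by the dihalomethane, with halogen-philic attack on iodine or carbenoid formation from excess amide base taking over. Fallback: enolate 6 from 5 is treated with monomeric formaldehyde (cracked paraformaldehyde, THF, −78 °C) in an aldol addition to give tert-butyl 2-(6-bromo-2,3-dimethoxyphenyl)-3-hydroxy-2-methylpropanoate F7. An Appel reaction (PPh3, CCl4, MeCN, 60 °C), which cannot trigger retro-aldol cleavage because it is not basic, returns to the route at 7.

**Step 6.** The concern is incomplete separation of the antipodes or low throughput on scale, and an assignment of configuration that rests on a single crystal structure. Fallback by classical resolution: racemic 8 is deprotected as in step 7 to racemic 1-(chloromethyl)-5,6-dimethoxy-1,2-dihydrobenzocyclobutene-1-carboxylic acid F8. Fractional crystallisation with the appropriate enantiomer of 1-phenylethylamine from i-PrOH–EtOAc should give the less soluble diastereomeric salt, 1-phenylethylammonium (R)-1-(chloromethyl)-5,6-dimethoxy-1,2-dihydrobenzocyclobutene-1-carboxylate F9. Mirror-image amines must give mirror-image results, and the one found to crystallise with the (R)-acid is used. Partition between EtOAc and 1 M HCl returns to the route at 10.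

## Further compounds

F1 | step 11 | (S)-1-(chloromethyl)-5,6-dimethoxy-1,2-dihydrobenzocyclobutene-1-carbonyl chloride | O=C(Cl)[C@@]1(CCl)Cc2ccc(OC)c(OC)c21
F2 | step 11 | 2-bromo-3,5-dimethoxyphenol | COc1cc(O)c(Br)c(OC)c1
F3 | step 11 | 2-bromo-3,5-dimethoxyphenyl (R)-1-(chloromethyl)-5,6-dimethoxy-1,2-dihydrobenzocyclobutene-1-carboxylate | COc1cc(OC(=O)[C@@]2(CCl)Cc3ccc(OC)c(OC)c32)c(Br)c(OC)c1
F4 | step 5 | tert-butyl 3-(benzyloxy)-2-(6-bromo-2,3-dimethoxyphenyl)-2-methylpropanoate, racemic | COc1ccc(Br)c(C(C)(COCc2ccccc2)C(=O)OC(C)(C)C)c1OC
F5 | step 5 | tert-butyl 1-[(benzyloxy)methyl]-5,6-dimethoxy-1,2-dihydrobenzocyclobutene-1-carboxylate, racemic | CC(C)(C)OC(=O)C1(COCc3ccccc3)Cc2ccc(OC)c(OC)c21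
F6 | step 5 | tert-butyl 1-(hydroxymethyl)-5,6-dimethoxy-1,2-dihydrobenzocyclobutene-1-carboxylate, racemic | CC(C)(C)OC(=O)C1(CO)Cc2ccc(OC)c(OC)c21
F7 | step 4 | tert-butyl 2-(6-bromo-2,3-dimethoxyphenyl)-3-hydroxy-2-methylpropanoate, racemic | COc1ccc(Br)c(C(C)(CO)C(=O)OC(C)(C)C)c1OC
F8 | step 6 | 1-(chloromethyl)-5,6-dimethoxy-1,2-dihydrobenzocyclobutene-1-carboxylic acid, racemic | OC(=O)C1(CCl)Cc2ccc(OC)c(OC)c21
F9 | step 6 | 1-phenylethylammonium (R)-1-(chloromethyl)-5,6-dimethoxy-1,2-dihydrobenzocyclobutene-1-carboxylate (one enantiomer of the amine, its stereocentre left unspecified in the SMILES) | [O-]C(=O)[C@@]1(CCl)Cc2ccc(OC)c(OC)c21.CC([NH3+])c1ccccc1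
A1 | alternative 1 | (S)-5,5',7'-trimethoxy-4,6-bis(trimethylsilyl) spiro chromanone (5,7-dimethoxychroman-4-one spiro-fused at C3 to C1 of 5-methoxy-4,6-bis(trimethylsilyl)-1,2-dihydrobenzocyclobutene) | COc1cc(OC)c2c(c1)OC[C@@]1(Cc3cc([Si](C)(C)C)c(OC)c([Si](C)(C)C)c31)C2=O
A2 | alternative 1 | (S)-5,7-dimethoxy-3-(prop-2-yn-1-yl)-3-[(trimethylsilyl)ethynyl]chroman-4-one | COc1cc(OC)c2c(c1)OC[C@@](C#C[Si](C)(C)C)(CC#C)C2=O
A3 | alternative 1 | methoxy(trimethylsilyl)acetylene | COC#C[Si](C)(C)C
A4 | alternative 2 | methyl (S)-5,6-dimethoxy-1-methyl-1,2-dihydrobenzocyclobutene-1-carboxylate | COC(=O)[C@@]1(C)Cc2ccc(OC)c(OC)c21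
A5 | alternative 2 | methyl 2-(6-bromo-2,3-dimethoxyphenyl)-2-methylpropanoate | COC(=O)C(C)(C)c1c(Br)ccc(OC)c1OC
A6 | alternative 2 | (S)-spiro β-lactone of 1-(hydroxymethyl)-5,6-dimethoxy-1,2-dihydrobenzocyclobutene-1-carboxylic acid | O=C1OC[C@@]12Cc3ccc(OC)c(OC)c32
A7 | alternative 3 | (S)-3-(6-bromo-2,3-dimethoxyphenyl)-5,7-dimethoxy-3-methylchroman-4-one | COc1cc(OC)c2c(c1)OC[C@](C)(c1c(Br)ccc(OC)c1OC)C2=O
A8 | alternative 3 | 2-{[2-(6-bromo-2,3-dimethoxyphenyl)prop-2-en-1-yl]oxy}-4,6-dimethoxybenzaldehyde | COc1cc(OC)c(C=O)c(OCC(=C)c2c(Br)ccc(OC)c2OC)c1
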